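**Assumption:** the target has no stereocentre and no stereogenic double bond, so the SMILES describes one achiral compound and no stereocontrol is needed; 4-bromo-2-fluoro-6-methylbenzaldehyde is taken as a catalogue building block.

## Retrosynthetic overview

1. The isocoumarin lactone is closed last, by acid enol-lactonisation of a methyl 2-(2-oxoheptyl)benzoate after removal of two MOM groups.
2. The keto ester comes from C3–C4 bond formation: Claisen-type C-acylation of a laterally deprotonated o-toluate ester (already carrying the diaryl ether) with N-methoxy-N-methylhexanamide.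
3. The toluate comes from SNAr of a hindered B-ring phenol on 4-bromo-2-fluoro-6-methylbenzaldehyde, then CHO → CO2Me and Br → OH → OMOM.
4. The B-ring phenol comes from 2-hydroxy-4-methoxybenzaldehyde: MOM protection, Dakin oxidation, ortho-formylation, Wittig, hydrogenation.
5. Ring order: both benzene rings are bought; only the pyranone ring is built, in the final step.

## Route

Step 1
Reactants: 1 2-hydroxy-4-methoxybenzaldehyde
Product: 2 4-methoxy-2-(methoxymethoxy)benzaldehyde
Conditions: MOMCl, i-Pr2NEt, CH2Cl2, 0 °C → rt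
Reagents that add atoms: chloromethyl methyl ether (MOMCl), COCCl
Why: O-alkylation of the phenol with the reactive α-chloro ether (MOM protection) masks the future B-ring hydroxyl as an acetal that tolerates the later base, Pd, oxidant and LDA steps.

Step 2
Reactants: 2 4-methoxy-2-(methoxymethoxy)benzaldehyde
Product: 4 4-methoxy-2-(methoxymethoxy)phenol, via aryl formate 3 (not isolated)
Conditions: mCPBA, CH2Cl2, 0 °C → rt; NaHCO3 wash; then Et3N (cat.), MeOH, rt
Reagents that add atoms: m-chloroperoxybenzoic acid (mCPBA), O=C(OO)c1cccc(Cl)c1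
Why: Baeyer–Villiger (Dakin-type) oxidation, in which the electron-rich aryl group (ortho- and para-alkoxy) migrates in preference to H, and the resulting formate is cleaved by mild methanolysis.

Step 3
Reactants: 4 4-methoxy-2-(methoxymethoxy)phenol
Product: 5 2-hydroxy-5-methoxy-3-(methoxymethoxy)benzaldehyde
Conditions: MgCl2, Et3N, (CH2O)n, MeCN, reflux
Reagents that add atoms: paraformaldehyde (as formaldehyde), C=O
Why: Casnati–Skattebøl magnesium-mediated ortho-formylation delivers formaldehyde only ortho to the phenoxide, and the single free ortho position is the one required; a second formaldehyde takes up the hydride.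

Step 4
Reactants: 5 2-hydroxy-5-methoxy-3-(methoxymethoxy)benzaldehyde
Product: 6 4-methoxy-2-(methoxymethoxy)-6-(pent-1-en-1-yl)phenol (E/Z mixture)
Conditions: n-BuPPh3Br (2.5 equiv), KOtBu (2.5 equiv), THF, 0 °C → rt; NH4Cl work-up
Reagents that add atoms: butyltriphenylphosphonium bromide, CCCC[P+](c1ccccc1)(c1ccccc1)c1ccccc1.[Br-]
Why: Wittig olefination with the non-stabilised butylidene ylide, where the extra base covers the free phenol and the alkene geometry is irrelevant because the double bond is reduced next.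

Step 5
Reactants: 6 4-methoxy-2-(methoxymethoxy)-6-(pent-1-en-1-yl)phenol
Product: 7 4-methoxy-2-(methoxymethoxy)-6-pentylphenol
Conditions: H2 (1 atm), 10% Pd/C, EtOAc, rt
Reagents that add atoms: none
Why: Heterogeneous catalytic hydrogenation saturates the styrenyl alkene while MOM and methyl ethers are inert to H2/Pd.

Step 6
Reactants: 7 4-methoxy-2-(methoxymethoxy)-6-pentylphenol; 8 4-bromo-2-fluoro-6-methylbenzaldehyde
Product: 9 4-bromo-2-[4-methoxy-2-(methoxymethoxy)-6-pentylphenoxy]-6-methylbenzaldehyde
Conditions: K2CO3, DMF, 90 °C, N2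
Reagents that add atoms: none
Why: SNAr, in which the electron-rich phenoxide displaces the fluoride ortho to the formyl group through an aldehyde-stabilised Meisenheimer complex; fluoride reacts far faster than the para bromide.

Step 7
Reactants: 9 4-bromo-2-[4-methoxy-2-(methoxymethoxy)-6-pentylphenoxy]-6-methylbenzaldehyde
Product: 10 4-bromo-2-[4-methoxy-2-(methoxymethoxy)-6-pentylphenoxy]-6-methylbenzoic acid
Conditions: NaClO2, NaH2PO4, 2-methyl-2-butene, t-BuOH/THF/H2O, 0 °C → rt
Reagents that add atoms: sodium chlorite, [Na+].[O-]Cl=O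
Why: Pinnick oxidation converts the hindered, non-enolisable aldehyde to the acid under buffered conditions that spare MOM, aryl bromide and diaryl ether, with the alkene scavenging HOCl.

Step 8
Reactants: 10 4-bromo-2-[4-methoxy-2-(methoxymethoxy)-6-pentylphenoxy]-6-methylbenzoic acid
Product: 11 methyl 4-bromo-2-[4-methoxy-2-(methoxymethoxy)-6-pentylphenoxy]-6-methylbenzoate
Conditions: MeI, K2CO3, DMF, rt
Reagents that add atoms: iodomethane, CI
Why: SN2 O-alkylation of the carboxylate avoids tetrahedral attack at the 2,6-disubstituted carboxyl carbon, which would make Fischer esterification slow.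

Step 9
Reactants: 11 methyl 4-bromo-2-[4-methoxy-2-(methoxymethoxy)-6-pentylphenoxy]-6-methylbenzoate
Product: 12 methyl 2-[4-methoxy-2-(methoxymethoxy)-6-pentylphenoxy]-6-methyl-4-(4,4,5,5-tetramethyl-1,3,2-dioxaborolan-2-yl)benzoate
Conditions: B2pin2, Pd(dppf)Cl2 (5 mol %), KOAc, 1,4-dioxane, 90 °C
Reagents that add atoms: bis(pinacolato)diboron, CC1(C)OB(OC1(C)C)B1OC(C)(C)C(C)(C)O1
Why: Miyaura borylation of the unhindered aryl bromide para to the ester proceeds with a base too weak to touch the ester or the MOM ether.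

Step 10
Reactants: 12 methyl 2-[4-methoxy-2-(methoxymethoxy)-6-pentylphenoxy]-6-methyl-4-(4,4,5,5-tetramethyl-1,3,2-dioxaborolan-2-yl)benzoate
Product: 13 methyl 4-hydroxy-2-[4-methoxy-2-(methoxymethoxy)-6-pentylphenoxy]-6-methylbenzoate
Conditions: 30% H2O2, aq. NaOH, THF, 0 °C
Reagents that add atoms: hydrogen peroxide, OO
Why: Oxidation of the aryl boronate by hydroperoxide (1,2-aryl shift from boron to oxygen) gives the phenol at the same carbon, and the hindered ester survives brief cold base.

Step 11
Reactants: 13 methyl 4-hydroxy-2-[4-methoxy-2-(methoxymethoxy)-6-pentylphenoxy]-6-methylbenzoate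
Product: 14 methyl 4-(methoxymethoxy)-2-[4-methoxy-2-(methoxymethoxy)-6-pentylphenoxy]-6-methylbenzoate
Conditions: MOMCl, i-Pr2NEt, CH2Cl2, 0 °C → rt
Reagents that add atoms: chloromethyl methyl ether (MOMCl), COCCl
Why: MOM protection of the acidic para-hydroxybenzoate OH removes the proton that would consume LDA and deactivate the lateral deprotonation.

Step 12
Reactants: 15 hexanoyl chloride; 16 N,O-dimethylhydroxylamine hydrochloride
Product: 17 N-methoxy-N-methylhexanamide
Conditions: Et3N (2.2 equiv), CH2Cl2, 0 °C → rt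
Reagents that add atoms: none
Why: N-acylation of the hydroxylamine by the acid chloride gives the Weinreb amide, an acyl donor that cannot add a carbanion twice.

Step 13
Reactants: 14 methyl 4-(methoxymethoxy)-2-[4-methoxy-2-(methoxymethoxy)-6-pentylphenoxy]-6-methylbenzoate; 17 N-methoxy-N-methylhexanamide
Product: 18 methyl 4-(methoxymethoxy)-2-[4-methoxy-2-(methoxymethoxy)-6-pentylphenoxy]-6-(2-oxoheptyl)benzoate
Conditions: LDA (1.2 equiv), THF, −78 °C, 30 min; then 17 (1.5 equiv), −78 → −20 °C; AcOH quench
Reagents that add atoms: none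
Why: Crossed Claisen-type condensation (o-toluate anion acylation): LDA removes a proton from the ring methyl group, the vinylogous α-position of the ester, and the carbanion is C-acylated once by the Weinreb amide, while the 2,6-disubstituted ester is too hindered to self-condense at −78 °C.

Step 14
Reactants: 18 methyl 4-(methoxymethoxy)-2-[4-methoxy-2-(methoxymethoxy)-6-pentylphenoxy]-6-(2-oxoheptyl)benzoate
Product: 20 6-hydroxy-8-(2-hydroxy-4-methoxy-6-pentylphenoxy)-3-pentyl-1H-isochromen-1-one (NP-007099), via diphenol keto ester 19 (not isolated)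
Conditions: HCl (3 M in MeOH), 45 °C; concentrate; then p-TsOH·H2O (cat.), toluene, 110 °C, N2
Reagents that add atoms: none
Why: Acidic methanolysis removes both MOM acetals (formaldehyde trapped as its dimethyl acetal), then acid-catalysed enol-lactonisation of the 2-(2-oxoalkyl)benzoate with loss of methanol closes the six-membered isocoumarin ring, which is favoured over seven-membered depsidone formation.

## Compound list

1 | 2-hydroxy-4-methoxybenzaldehyde | COc1ccc(C=O)c(O)c1 | starting material
2 | 4-methoxy-2-(methoxymethoxy)benzaldehyde | COCOc1cc(OC)ccc1C=O | intermediate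
3 | 4-methoxy-2-(methoxymethoxy)phenyl formate | COCOc1cc(OC)ccc1OC=O | intermediate (not isolated)
4 | 4-methoxy-2-(methoxymethoxy)phenol | COCOc1cc(OC)ccc1O | intermediate
5 | 2-hydroxy-5-methoxy-3-(methoxymethoxy)benzaldehyde | COCOc1cc(OC)cc(C=O)c1O | intermediate
6 | 4-methoxy-2-(methoxymethoxy)-6-(pent-1-en-1-yl)phenol (E/Z mixture, geometry deliberately unspecified) | CCCC=Cc1cc(OC)cc(OCOC)c1O | intermediate
7 | 4-methoxy-2-(methoxymethoxy)-6-pentylphenol | CCCCCc1cc(OC)cc(OCOC)c1O | intermediate
8 | 4-bromo-2-fluoro-6-methylbenzaldehyde | Cc1cc(Br)cc(F)c1C=O | starting material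
9 | 4-bromo-2-[4-methoxy-2-(methoxymethoxy)-6-pentylphenoxy]-6-methylbenzaldehyde | CCCCCc1cc(OC)cc(OCOC)c1Oc1cc(Br)cc(C)c1C=O | intermediate
10 | 4-bromo-2-[4-methoxy-2-(methoxymethoxy)-6-pentylphenoxy]-6-methylbenzoic acid | CCCCCc1cc(OC)cc(OCOC)c1Oc1cc(Br)cc(C)c1C(=O)O | intermediate
11 | methyl 4-bromo-2-[4-methoxy-2-(methoxymethoxy)-6-pentylphenoxy]-6-methylbenzoate | CCCCCc1cc(OC)cc(OCOC)c1Oc1cc(Br)cc(C)c1C(=O)OC | intermediate
12 | methyl 2-[4-methoxy-2-(methoxymethoxy)-6-pentylphenoxy]-6-methyl-4-(4,4,5,5-tetramethyl-1,3,2-dioxaborolan-2-yl)benzoate | CCCCCc1cc(OC)cc(OCOC)c1Oc1cc(B2OC(C)(C)C(C)(C)O2)cc(C)c1C(=O)OC | intermediate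
13 | methyl 4-hydroxy-2-[4-methoxy-2-(methoxymethoxy)-6-pentylphenoxy]-6-methylbenzoate | CCCCCc1cc(OC)cc(OCOC)c1Oc1cc(O)cc(C)c1C(=O)OC | intermediate
14 | methyl 4-(methoxymethoxy)-2-[4-methoxy-2-(methoxymethoxy)-6-pentylphenoxy]-6-methylbenzoate | CCCCCc1cc(OC)cc(OCOC)c1Oc1cc(OCOC)cc(C)c1C(=O)OC | intermediate
15 | hexanoyl chloride | CCCCCC(=O)Cl | starting material
16 | N,O-dimethylhydroxylamine hydrochloride | CNOC.Cl | starting material
17 | N-methoxy-N-methylhexanamide | CCCCCC(=O)N(C)OC | intermediate
18 | methyl 4-(methoxymethoxy)-2-[4-methoxy-2-(methoxymethoxy)-6-pentylphenoxy]-6-(2-oxoheptyl)benzoate | CCCCCC(=O)Cc1cc(OCOC)cc(Oc2c(CCCCC)cc(OC)cc2OCOC)c1C(=O)OC | intermediate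
19 | methyl 4-hydroxy-2-(2-hydroxy-4-methoxy-6-pentylphenoxy)-6-(2-oxoheptyl)benzoate | CCCCCC(=O)Cc1cc(O)cc(Oc2c(CCCCC)cc(OC)cc2O)c1C(=O)OC | intermediate (not isolated)
20 | 6-hydroxy-8-(2-hydroxy-4-methoxy-6-pentylphenoxy)-3-pentyl-1H-isochromen-1-one (NP-007099, achiral) | CCCCCc1cc2cc(O)cc(Oc3c(O)cc(OC)cc3CCCCC)c2c(=O)o1 | target

## Summary

Total step count: 14.
Longest linear sequence: 13 steps (steps 1–11, 13 and 14, from compound 1); step 12 is a one-step side branch.

The three steps most likely to fail:

**Step 6 (SNAr with a di-ortho-substituted phenoxide).** The risk is a slow reaction or aldehyde-derived by-products. The fallback sets out from 7 and uses a smaller, more strongly activating ortho group. Compound 7 and commercial 4-bromo-2-fluoro-6-methylbenzonitrile (K2CO3, DMSO, 80 °C) give 4-bromo-2-[4-methoxy-2-(methoxymethoxy)-6-pentylphenoxy]-6-methylbenzonitrile F1. Partial reduction of this nitrile with DIBAL-H (toluene, −78 °C), followed by mild aqueous citric acid hydrolysis of the aldimine, gives aldehyde 9, where the route is rejoined.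

**Step 13 (lateral deprotonation and acylation).** The risk is proton transfer from the enolisable amide to the carbanion or incomplete acylation. The fallback sets out from 14 and forms the ketone from the other side. The same LDA-generated benzylic anion is trapped with CO2, which cannot be enolised, to give {2-(methoxycarbonyl)-5-(methoxymethoxy)-3-[4-methoxy-2-(methoxymethoxy)-6-pentylphenoxy]phenyl}acetic acid F2. Activation with CDI and addition of N,O-dimethylhydroxylamine hydrochloride gives methyl 2-{2-[methoxy(methyl)amino]-2-oxoethyl}-4-(methoxymethoxy)-6-[4-methoxy-2-(methoxymethoxy)-6-pentylphenoxy]benzoate F3. Single addition of pentylmagnesium bromide (THF, −20 °C) to this amide, with the hindered methyl ester untouched, gives keto ester 18, where the route is rejoined.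

**Step 14 (deprotection and lactonisation of the free diphenol).** The risk is competing attack of the B-ring hydroxyl on the ester (depsidone), formaldehyde-derived by-products or incomplete ring closure. The fallback sets out from 18 and closes the ring while both MOM groups are still in place. LiI in EtOAc at reflux cleaves the hindered methyl ester by SN2 attack at the methyl group to give 4-(methoxymethoxy)-2-[4-methoxy-2-(methoxymethoxy)-6-pentylphenoxy]-6-(2-oxoheptyl)benzoic acid F4. Cyclodehydration of this keto acid with Ac2O/Et3N (cat. DMAP, CH2Cl2, rt) gives 6-(methoxymethoxy)-8-[4-methoxy-2-(methoxymethoxy)-6-pentylphenoxy]-3-pentyl-1H-isochromen-1-one F5. Brief treatment with HCl in MeOH at rt then removes the two MOM groups and gives target 20 directly.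

## Further compounds

F1 | step 6 | 4-bromo-2-[4-methoxy-2-(methoxymethoxy)-6-pentylphenoxy]-6-methylbenzonitrile | CCCCCc1cc(OC)cc(OCOC)c1Oc1cc(Br)cc(C)c1C#N
F2 | step 13 | {2-(methoxycarbonyl)-5-(methoxymethoxy)-3-[4-methoxy-2-(methoxymethoxy)-6-pentylphenoxy]phenyl}acetic acid | OC(=O)Cc1cc(OCOC)cc(Oc2c(CCCCC)cc(OC)cc2OCOC)c1C(=O)OC
F3 | step 13 | methyl 2-{2-[methoxy(methyl)amino]-2-oxoethyl}-4-(methoxymethoxy)-6-[4-methoxy-2-(methoxymethoxy)-6-pentylphenoxy]benzoate | CON(C)C(=O)Cc1cc(OCOC)cc(Oc2c(CCCCC)cc(OC)cc2OCOC)c1C(=O)OC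
F4 | step 14 | 4-(methoxymethoxy)-2-[4-methoxy-2-(methoxymethoxy)-6-pentylphenoxy]-6-(2-oxoheptyl)benzoic acid | CCCCCC(=O)Cc1cc(OCOC)cc(Oc2c(CCCCC)cc(OC)cc2OCOC)c1C(=O)O
F5 | step 14 | 6-(methoxymethoxy)-8-[4-methoxy-2-(methoxymethoxy)-6-pentylphenoxy]-3-pentyl-1H-isochromen-1-one | CCCCCc1cc2cc(OCOC)cc(Oc3c(CCCCC)cc(OC)cc3OCOC)c2c(=O)o1
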